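The data are calculated from invented constants; the scatter is artificial.

In a one-step world, where the single-handed catalyst turns left-handed substrate into left-handed product and nothing feeds it, this racemic flask stops at the left-handed share of the charge, 50.0 %, the ceiling. That symmetric share is my zero: left-handed product above it has crossed over from the right-handed charge.

| setting | red | blue | flask |
|---|---|---|---|
| left-handed substrate | 34 mM | 34 mM | 34 mM |
| right-handed substrate | 34 mM | 34 mM | 34 mM |
| gas | 3.6 mM (held) | 3.6 mM (held) | 3.6 mM (held) |
| precatalyst | 10 mol% | 5 mol% | 10 mol% |
| remark | the very flask that is asked about, followed so far | run made earlier |  |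
| time |  |  | 50 min |

- red (time / min: left-handed product / %, right-handed product / %): 0.833: 2.2, 0; 1.33: 2.1, 0.8; 2.00: 5.8, 0; 3.00: 7.0, 0; 4.00: 10.9, 0; 6.00: 13.1, 0; 10.0: 25.3, 1.1
- blue (time / min: left-handed product / %, right-handed product / %): 1.50: 4.8, 0; 2.50: 7.0, 0.7; 4.00: 9.8, 1.6; 6.00: 14.2, 0; 8.00: 19.6, 1.0; 12.0: 32.3, 0.9; 20.0: 51.1, 0

(standard deviation of a reading: 1 percentage point)

- left-handed product and right-handed product together, in percent of the left-handed substrate and right-handed substrate charged together, at 50 min
- excess of left-handed product over right-handed product in the product at 50 min
- whether the exchange between left-handed substrate and right-handed substrate keeps pace with the reaction: how far the product's excess at 50 min gets from its value without exchange to its value with instant exchange (above 80 % keeps pace, below 20 % hardly takes part, else lags behind)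

- catalyst is single-handed; left-handed substrate and right-handed substrate are mirror images of each other, charged as a racemate, each of them at the stated concentration
- at the start none of the gas is in solution
- an excess is below zero if the other one leads

Here is the red flask as I hand it over. At its last reading, 10.0 min, it holds 25.3 % of left-handed product, and its line needs 39.5 min for the whole charge. The blue run, with half the precatalyst, needs 39.1 min, so I take the pace to come from the gas, and I ask you to leave the held gas and the stirring as they are. At that pace the ceiling takes 19.6 min. Blue's 51.1 % at 20.0 min lies on the ceiling within the scatter, so that reading proves no crossing. No reading of either run stands clearly above the ceiling, so a stall could not show yet and the runs leave the exchange open; I wager that it feeds the line. If it does, then when you come at 50 min, which is later than the 39.1 min, I expect product close to the whole charge, 100 %.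

The forecast stands lower than my reckoning, at 88 %, with an excess of 96 % and an exchange that keeps pace: “I lean towards exchange, with some late slowing”.

The red flask gives 98.9 % with an excess of 95.5 %, and its exchange keeps pace, 96 % of the way to the excess with instant exchange.

    2 catalyst ⇌ resting dimer (K = 460 L mol⁻¹, k = 4400 L mol⁻¹ min⁻¹)
    gas ⇌ partner, rate k2*(csat - [partner]) (kL = 0.540 min⁻¹)
    partner + catalyst + left-handed substrate → catalyst + left-handed product (k = 3.70 × 10⁵ L² mol⁻² min⁻¹)
    left-handed substrate ⇌ right-handed substrate (k = 0.150 min⁻¹)
    partner + catalyst + right-handed substrate → catalyst + right-handed product (k = 4100 L² mol⁻² min⁻¹)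
    precatalyst → catalyst (k = 0.460 min⁻¹)

The exchange relaxes with a half-life of 2.31 min, both directions counted, which is shorter than the 19.6 min the line takes for the ceiling's worth of charge. At 50.0 min the red flask holds 96.7 % of left-handed product and 0.0851 % of left-handed substrate, together 47 percentage points above the ceiling, which is 93.6 % of the right-handed charge crossed over, and the neighbour flask with 2.5 mol% of precatalyst holds 95.0 % and 0.653 % of the same two, which is 91.3 % crossed over.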